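## Retrosynthetic overview

1. Target 39 ⇐ hydrolysis of enol lactone 38 ⇐ catalyst-controlled dearomative C-6 prenylation (the proposed new step) of aromatic tricycle 37 with prenyl carbonate 22.
2. 37 ⇐ carbene-catalysed [3+3] annulation of chromanone 35 with ynal 36 (sets the benzylic centre, closes the lactone ring).
3. 35 ⇐ Mitsunobu closure of the chromanone ring in β-hydroxy ketone 33 ⇐ aryl iodide 29 + syn-aldol-derived aldehyde 20.
4. 29 ⇐ ortho-lithiation/alkylation of the TIPS/MOM-differentiated phloroglucinol 25 with the triflate of alcohol 13 (Evans alkylation, Wittig).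
5. Ring order: benzene ring (phloroglucinol, bought) → chromanone ring → lactone ring → dearomatisation of the benzene ring → lactone opened.

Assumption: the absolute sense of induction of the two catalyst-controlled steps (21 and 22) is taken as drawn for the catalyst enantiomer named; if the first run shows the opposite sense, the mirror-image catalyst is used and nothing else changes.

## Route

Step 1
Reactants: 1 5-methylhex-5-enoic acid; 2 (4S)-4-benzyl-1,3-oxazolidin-2-one
Product: 4 (4S)-4-benzyl-3-(5-methylhex-5-enoyl)-1,3-oxazolidin-2-one, via mixed pivalic anhydride 3 (not isolated)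
Conditions: t-BuCOCl, Et3N, THF, −20 °C; then 2, LiCl, −20 °C to rt
Reagents that add atoms: none
Why: N-acylation of the Evans auxiliary through the mixed pivalic anhydride, which transfers only the less hindered acyl group; no stereocentre is formed.

Step 2
Reactants: 4 (4S)-4-benzyl-3-(5-methylhex-5-enoyl)-1,3-oxazolidin-2-one; 5 benzyl chloromethyl ether
Product: 7 (4S)-4-benzyl-3-[(2R)-2-[(benzyloxy)methyl]-5-methylhex-5-enoyl]-1,3-oxazolidin-2-one, via sodium enolate 6 (not isolated)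
Conditions: NaN(SiMe3)2, THF, −78 °C; then 5, −78 to −40 °C
Reagents that add atoms: none
Why: Evans asymmetric enolate alkylation: the chelated (Z)-enolate is shielded on one face by the 4-benzyl group, so the chloromethyl ether enters from the other face and sets the (R) centre that becomes the side-chain stereocentre.

Step 3
Reactants: 7 (4S)-4-benzyl-3-[(2R)-2-[(benzyloxy)methyl]-5-methylhex-5-enoyl]-1,3-oxazolidin-2-one
Product: 8 (2S)-2-[(benzyloxy)methyl]-5-methylhex-5-en-1-ol
Conditions: LiBH4, H2O (1.1 equiv), Et2O, 0 °C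
Reagents that add atoms: none
Why: Reductive cleavage of the N-acyloxazolidinone by hydride attack on the exocyclic carbonyl gives the primary alcohol without touching the α-centre (the descriptor changes by priority only).

Step 4
Reactants: 8 (2S)-2-[(benzyloxy)methyl]-5-methylhex-5-en-1-ol
Product: 9 (2R)-2-[(benzyloxy)methyl]-5-methylhex-5-enal
Conditions: Dess–Martin periodinane, pyridine, CH2Cl2, 0 °C to rt
Reagents that add atoms: none
Why: Dess–Martin oxidation is neutral and fast, so the α-branched β-alkoxy aldehyde forms without epimerisation or β-elimination and is used at once.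

Step 5
Reactants: 9 (2R)-2-[(benzyloxy)methyl]-5-methylhex-5-enal; 10 isopropyltriphenylphosphonium iodide
Product: 12 benzyl (2S)-5-methyl-2-(2-methylprop-1-en-1-yl)hex-5-en-1-yl ether, via phosphorus ylide 11 (not isolated)
Conditions: 10, n-BuLi, THF, 0 °C; then 9, −78 °C to rt
Reagents that add atoms: none
Why: Wittig olefination with a non-stabilised ylide; the symmetric isopropylidene unit raises no alkene-geometry question and cold addition preserves the α-centre.

Step 6
Reactants: 12 benzyl (2S)-5-methyl-2-(2-methylprop-1-en-1-yl)hex-5-en-1-yl ether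
Product: 13 (2S)-5-methyl-2-(2-methylprop-1-en-1-yl)hex-5-en-1-ol
Conditions: Li, NH3 (l), THF, −78 °C; then NH4Cl
Reagents that add atoms: none
Why: Dissolving-metal (Birch-type) cleavage of the benzylic C–O bond by electron transfer leaves the isolated alkenes untouched, which hydrogenolysis would not.

Step 7
Reactants: 14 (4S)-4-benzyl-3-propanoyl-1,3-oxazolidin-2-one; 15 acetaldehyde
Product: 17 (4S)-4-benzyl-3-[(2S,3R)-3-hydroxy-2-methylbutanoyl]-1,3-oxazolidin-2-one, via boron enolate 16 (not isolated)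
Conditions: Bu2BOTf, i-Pr2NEt, CH2Cl2, −78 to 0 °C; then 15, −78 to 0 °C; H2O2, MeOH, pH 7 buffer
Reagents that add atoms: none
Why: Evans syn-aldol reaction: the (Z)-dibutylboron enolate reacts through a closed Zimmerman–Traxler chair with the auxiliary dipole opposed, giving the (2S,3R) syn adduct.

Step 8
Reactants: 17 (4S)-4-benzyl-3-[(2S,3R)-3-hydroxy-2-methylbutanoyl]-1,3-oxazolidin-2-one
Product: 18 (4S)-4-benzyl-3-[(2S,3R)-3-{[tert-butyl(dimethyl)silyl]oxy}-2-methylbutanoyl]-1,3-oxazolidin-2-one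
Conditions: TBSOTf, 2,6-lutidine, CH2Cl2, −78 to 0 °C
Reagents that add atoms: tert-butyldimethylsilyl trifluoromethanesulfonate, CC(C)(C)[Si](C)(C)OS(=O)(=O)C(F)(F)F
Why: Silylation of the secondary alcohol with a silyl triflate and a hindered base blocks retro-aldol in the following steps.

Step 9
Reactants: 18 (4S)-4-benzyl-3-[(2S,3R)-3-{[tert-butyl(dimethyl)silyl]oxy}-2-methylbutanoyl]-1,3-oxazolidin-2-one
Product: 19 (2R,3R)-3-{[tert-butyl(dimethyl)silyl]oxy}-2-methylbutan-1-ol
Conditions: LiBH4, H2O (1.1 equiv), Et2O, 0 °C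
Reagents that add atoms: none
Why: Reductive removal of the auxiliary with LiBH4 leaves both stereocentres untouched (the C-2 descriptor changes by priority only).

Step 10
Reactants: 19 (2R,3R)-3-{[tert-butyl(dimethyl)silyl]oxy}-2-methylbutan-1-ol
Product: 20 (2S,3R)-3-{[tert-butyl(dimethyl)silyl]oxy}-2-methylbutanal
Conditions: Dess–Martin periodinane, pyridine, CH2Cl2, 0 °C
Reagents that add atoms: none
Why: Dess–Martin oxidation gives the α-chiral β-silyloxy aldehyde under neutral conditions without epimerisation; it is used directly.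

Step 11
Reactants: 21 3-methylbut-2-en-1-ol
Product: 22 tert-butyl 3-methylbut-2-en-1-yl carbonate
Conditions: Boc2O, DMAP (10 mol%), CH2Cl2, 0 °C to rt
Reagents that add atoms: di-tert-butyl dicarbonate, CC(C)(C)OC(=O)OC(=O)OC(C)(C)C
Why: DMAP-catalysed tert-butoxycarbonylation of a primary allylic alcohol gives the carbonate that later ionises with loss of CO2 and tert-butoxide.

Step 12
Reactants: 23 benzene-1,3,5-triol
Product: 24 5-{[tri(propan-2-yl)silyl]oxy}benzene-1,3-diol
Conditions: TIPSCl (1.0 equiv), imidazole, DMF, 0 °C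
Reagents that add atoms: chlorotri(propan-2-yl)silane, CC(C)[Si](Cl)(C(C)C)C(C)C
Why: Statistical monosilylation of the symmetric triol with one equivalent of a bulky silyl chloride gives the future chromanone-ring oxygen its own removable group.

Step 13
Reactants: 24 5-{[tri(propan-2-yl)silyl]oxy}benzene-1,3-diol
Product: 25 [3,5-bis(methoxymethoxy)phenoxy]tri(propan-2-yl)silane
Conditions: MOMCl, i-Pr2NEt, CH2Cl2, 0 °C to rt
Reagents that add atoms: chloromethyl methyl ether, COCCl
Why: O-alkylation of the two remaining phenols gives MOM acetals, which are strong ortho-directing groups for the next step.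

Step 14
Reactants: 25 [3,5-bis(methoxymethoxy)phenoxy]tri(propan-2-yl)silane; 13 (2S)-5-methyl-2-(2-methylprop-1-en-1-yl)hex-5-en-1-ol
Product: 28 {3,5-bis(methoxymethoxy)-4-[(2R)-5-methyl-2-(2-methylprop-1-en-1-yl)hex-5-en-1-yl]phenoxy}tri(propan-2-yl)silane, via aryllithium 26 (not isolated), via alkyl triflate 27 (not isolated)
Conditions: 25, n-BuLi, THF, 0 °C (gives 26); 13, Tf2O, 2,6-di-tert-butyl-4-methylpyridine, CH2Cl2, −78 °C (gives 27); 26 added to 27, −78 to −20 °C
Reagents that add atoms: none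
Why: Directed ortho-metalation occurs only between the two MOM ethers (the bulky TIPS ether neither directs nor tolerates flanking lithiation) and the aryllithium displaces the primary triflate by SN2; the stereocentre is β to the reacting carbon and untouched.

Step 15
Reactants: 28 {3,5-bis(methoxymethoxy)-4-[(2R)-5-methyl-2-(2-methylprop-1-en-1-yl)hex-5-en-1-yl]phenoxy}tri(propan-2-yl)silane
Product: 29 {2-iodo-3,5-bis(methoxymethoxy)-4-[(2R)-5-methyl-2-(2-methylprop-1-en-1-yl)hex-5-en-1-yl]phenoxy}tri(propan-2-yl)silane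
Conditions: NIS (1.0 equiv), CH2Cl2, −20 °C, dark
Reagents that add atoms: N-iodosuccinimide, O=C1CCC(=O)N1I
Why: Electrophilic aromatic iodination of the very electron-rich arene is far faster than attack on the alkenes, and the two free ring positions are equivalent by symmetry, so one regioisomer results.

Step 16
Reactants: 29 {2-iodo-3,5-bis(methoxymethoxy)-4-[(2R)-5-methyl-2-(2-methylprop-1-en-1-yl)hex-5-en-1-yl]phenoxy}tri(propan-2-yl)silane; 20 (2S,3R)-3-{[tert-butyl(dimethyl)silyl]oxy}-2-methylbutanal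
Product: 31 (1RS,2R,3R)-3-{[tert-butyl(dimethyl)silyl]oxy}-1-{2,4-bis(methoxymethoxy)-3-[(2R)-5-methyl-2-(2-methylprop-1-en-1-yl)hex-5-en-1-yl]-6-{[tri(propan-2-yl)silyl]oxy}phenyl}-2-methylbutan-1-ol, via aryllithium 30 (not isolated)
Conditions: n-BuLi, Et2O/THF, −95 °C, 5 min; then 20, −95 to −78 °C; H2O
Reagents that add atoms: none
Why: Iodine–lithium exchange at −95 °C outruns silyl migration from oxygen to carbon, and the aryllithium adds 1,2 to the aldehyde; the new carbinol centre is uncontrolled and is erased in step 17.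

Step 17
Reactants: 31 (1RS,2R,3R)-3-{[tert-butyl(dimethyl)silyl]oxy}-1-{2,4-bis(methoxymethoxy)-3-[(2R)-5-methyl-2-(2-methylprop-1-en-1-yl)hex-5-en-1-yl]-6-{[tri(propan-2-yl)silyl]oxy}phenyl}-2-methylbutan-1-ol
Product: 32 (2S,3R)-3-{[tert-butyl(dimethyl)silyl]oxy}-1-{2,4-bis(methoxymethoxy)-3-[(2R)-5-methyl-2-(2-methylprop-1-en-1-yl)hex-5-en-1-yl]-6-{[tri(propan-2-yl)silyl]oxy}phenyl}-2-methylbutan-1-one
Conditions: Dess–Martin periodinane, pyridine, CH2Cl2, 0 °C to rt
Reagents that add atoms: none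
Why: Dess–Martin oxidation converts the hindered, acid-sensitive benzylic alcohol into the aryl ketone under buffered conditions that spare the acetals, silyl ethers and alkenes.

Step 18
Reactants: 32 (2S,3R)-3-{[tert-butyl(dimethyl)silyl]oxy}-1-{2,4-bis(methoxymethoxy)-3-[(2R)-5-methyl-2-(2-methylprop-1-en-1-yl)hex-5-en-1-yl]-6-{[tri(propan-2-yl)silyl]oxy}phenyl}-2-methylbutan-1-one
Product: 33 (2S,3R)-3-hydroxy-1-{6-hydroxy-2,4-bis(methoxymethoxy)-3-[(2R)-5-methyl-2-(2-methylprop-1-en-1-yl)hex-5-en-1-yl]phenyl}-2-methylbutan-1-one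
Conditions: TBAF (3 equiv), AcOH (3 equiv), THF, 0 to 40 °C
Reagents that add atoms: none
Why: Fluoride cleaves both silyl ethers, and the acetic acid buffer suppresses retro-aldol and elimination of the β-hydroxy ketone.

Step 19
Reactants: 33 (2S,3R)-3-hydroxy-1-{6-hydroxy-2,4-bis(methoxymethoxy)-3-[(2R)-5-methyl-2-(2-methylprop-1-en-1-yl)hex-5-en-1-yl]phenyl}-2-methylbutan-1-one
Product: 34 (2S,3S)-5,7-bis(methoxymethoxy)-2,3-dimethyl-6-[(2R)-5-methyl-2-(2-methylprop-1-en-1-yl)hex-5-en-1-yl]-2,3-dihydro-4H-chromen-4-one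
Conditions: PPh3, DIAD, THF (0.01 M), 0 °C
Reagents that add atoms: none
Why: Intramolecular Mitsunobu etherification: the only free phenol displaces the activated secondary alcohol with inversion, turning the (3R) carbinol into the (2S) centre of the trans-2,3-dimethylchromanone while the α-methyl centre is kept; the other ortho oxygen is still a MOM ether, so the ring can close only one way.

Step 20
Reactants: 34 (2S,3S)-5,7-bis(methoxymethoxy)-2,3-dimethyl-6-[(2R)-5-methyl-2-(2-methylprop-1-en-1-yl)hex-5-en-1-yl]-2,3-dihydro-4H-chromen-4-one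
Product: 35 (2S,3S)-5,7-dihydroxy-2,3-dimethyl-6-[(2R)-5-methyl-2-(2-methylprop-1-en-1-yl)hex-5-en-1-yl]-2,3-dihydro-4H-chromen-4-one
Conditions: HCl (conc., cat.), MeOH, 40 °C
Reagents that add atoms: none
Why: Acid-catalysed acetal methanolysis removes both MOM groups; dilute acid at 40 °C leaves the alkenes and the chromanone stereocentres intact.

Step 21
Reactants: 35 (2S,3S)-5,7-dihydroxy-2,3-dimethyl-6-[(2R)-5-methyl-2-(2-methylprop-1-en-1-yl)hex-5-en-1-yl]-2,3-dihydro-4H-chromen-4-one; 36 3-phenylprop-2-ynal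
Product: 37 (2S,3S,10R)-5-hydroxy-2,3-dimethyl-6-[(2R)-5-methyl-2-(2-methylprop-1-en-1-yl)hex-5-en-1-yl]-10-phenyl-2,3,9,10-tetrahydro-4H,8H-pyrano[2,3-f]chromene-4,8-dione
Conditions: (5aR,10bS)-2-mesityl-5a,10b-dihydro-4H,6H-indeno[2,1-b][1,2,4]triazolo[4,3-d][1,4]oxazin-2-ium chloride (10 mol%), i-Pr2NEt (10 mol%), toluene, 40 °C
Reagents that add atoms: none
Why: Carbene-catalysed redox annulation of an ynal (formal [3+3], Coates–Claisen type): the α,β-unsaturated acyl azolium acylates the 7-OH and bonds to C-8, the only unsubstituted ring carbon, then lactonisation releases the carbene; the chiral triazolylidene shields one face of the acyl azolium and sets the (R) benzylic centre.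

Step 22
Reactants: 37 (2S,3S,10R)-5-hydroxy-2,3-dimethyl-6-[(2R)-5-methyl-2-(2-methylprop-1-en-1-yl)hex-5-en-1-yl]-10-phenyl-2,3,9,10-tetrahydro-4H,8H-pyrano[2,3-f]chromene-4,8-dione; 22 tert-butyl 3-methylbut-2-en-1-yl carbonate
Product: 38 (2S,3S,6S,10R)-2,3-dimethyl-6-(3-methylbut-2-en-1-yl)-6-[(2R)-5-methyl-2-(2-methylprop-1-en-1-yl)hex-5-en-1-yl]-10-phenyl-2,3,9,10-tetrahydro-4H,8H-pyrano[2,3-f]chromene-4,5,8(6H)-trione
Conditions: Pd2(dba)3·CHCl3 (2.5 mol%), (R,R)-DACH-phenyl Trost ligand (7.5 mol%), 22 (1.05 equiv), toluene, 0 °C to rt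
Reagents that add atoms: none
Why: Proposed new method: ligand-controlled dearomative C-prenylation of a fully substituted, lactone-locked acylphloroglucinol; zerovalent palladium ionises 22 to a cationic (1,1-dimethyl-π-allyl)palladium complex with loss of CO2, the tert-butoxide released deprotonates the chelated 5-OH of 37, and the phenoxide, whose O-7 is tied up in the lactone so that C-6 is the only soft carbon site next to the oxide that is not a ring-fusion atom, attacks the unsubstituted allyl terminus from outside the metal (any O-5 prenyl ether is re-ionised and funnels to the C-product), while an amide N–H of the diphosphine hydrogen-bonds to the O-5/C-4 carbonyl chelate and the chiral pocket exposes one face of the flat tricycle, so C-6 becomes (S) under catalyst control irrespective of the remote stereocentres; the closest known reaction type is the palladium-catalysed asymmetric allylic dearomatisation of naphthols (Tsuji–Trost type), together with the racemic palladium-catalysed dearomative allylation of acylphloroglucinols.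

Step 23
Reactants: 38 (2S,3S,6S,10R)-2,3-dimethyl-6-(3-methylbut-2-en-1-yl)-6-[(2R)-5-methyl-2-(2-methylprop-1-en-1-yl)hex-5-en-1-yl]-10-phenyl-2,3,9,10-tetrahydro-4H,8H-pyrano[2,3-f]chromene-4,5,8(6H)-trione
Product: 39 (3R)-3-{(2S,3S,6S)-4-hydroxy-2,3-dimethyl-6-(3-methylbut-2-en-1-yl)-6-[(2R)-5-methyl-2-(2-methylprop-1-en-1-yl)hex-5-en-1-yl]-5,7-dioxo-3,5,6,7-tetrahydro-2H-chromen-8-yl}-3-phenylpropanoic acid (CNP0155375.2)
Conditions: LiOH·H2O (3 equiv), THF/H2O, 0 °C; then 1 M HCl to pH 3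
Reagents that add atoms: water (delivered as hydroxide from LiOH·H2O), O
Why: Ester hydrolysis of the activated enol lactone at 0 °C frees the carboxylic acid and the C-7 carbonyl; the core sits as its stabilised enolate so no retro-Claisen cleavage occurs, and acidification gives the target as the drawn tautomer.

## Compound list

1 | 5-methylhex-5-enoic acid | C=C(C)CCCC(=O)O | starting material
2 | (4S)-4-benzyl-1,3-oxazolidin-2-one | O=C1N[C@@H](Cc2ccccc2)CO1 | starting material
3 | 5-methylhex-5-enoic pivalic anhydride | C=C(C)CCCC(=O)OC(=O)C(C)(C)C | intermediate (not isolated)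
4 | (4S)-4-benzyl-3-(5-methylhex-5-enoyl)-1,3-oxazolidin-2-one | C=C(C)CCCC(=O)N1[C@@H](Cc2ccccc2)COC1=O | intermediate
5 | benzyl chloromethyl ether | ClCOCc1ccccc1 | starting material
6 | sodium (Z)-enolate of 4 | C=C(C)CC/C=C(\[O-])N1[C@@H](Cc2ccccc2)COC1=O.[Na+] | intermediate (not isolated)
7 | (4S)-4-benzyl-3-[(2R)-2-[(benzyloxy)methyl]-5-methylhex-5-enoyl]-1,3-oxazolidin-2-one | C=C(C)CC[C@H](COCc1ccccc1)C(=O)N1[C@@H](Cc2ccccc2)COC1=O | intermediate
8 | (2S)-2-[(benzyloxy)methyl]-5-methylhex-5-en-1-ol | C=C(C)CC[C@H](COCc1ccccc1)CO | intermediate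
9 | (2R)-2-[(benzyloxy)methyl]-5-methylhex-5-enal | C=C(C)CC[C@H](COCc1ccccc1)C=O | intermediate
10 | isopropyltriphenylphosphonium iodide | CC(C)[P+](c1ccccc1)(c1ccccc1)c1ccccc1.[I-] | starting material
11 | isopropylidenetriphenylphosphorane | CC(C)=P(c1ccccc1)(c1ccccc1)c1ccccc1 | intermediate (not isolated)
12 | benzyl (2S)-5-methyl-2-(2-methylprop-1-en-1-yl)hex-5-en-1-yl ether | C=C(C)CC[C@H](COCc1ccccc1)C=C(C)C | intermediate
13 | (2S)-5-methyl-2-(2-methylprop-1-en-1-yl)hex-5-en-1-ol | C=C(C)CC[C@H](CO)C=C(C)C | intermediate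
14 | (4S)-4-benzyl-3-propanoyl-1,3-oxazolidin-2-one | CCC(=O)N1[C@@H](Cc2ccccc2)COC1=O | starting material
15 | acetaldehyde | CC=O | starting material
16 | dibutylboron (Z)-enolate of 14 | C/C=C(\OB(CCCC)CCCC)N1[C@@H](Cc2ccccc2)COC1=O | intermediate (not isolated)
17 | (4S)-4-benzyl-3-[(2S,3R)-3-hydroxy-2-methylbutanoyl]-1,3-oxazolidin-2-one | C[C@@H](O)[C@H](C)C(=O)N1[C@@H](Cc2ccccc2)COC1=O | intermediate
18 | (4S)-4-benzyl-3-[(2S,3R)-3-{[tert-butyl(dimethyl)silyl]oxy}-2-methylbutanoyl]-1,3-oxazolidin-2-one | C[C@@H](O[Si](C)(C)C(C)(C)C)[C@H](C)C(=O)N1[C@@H](Cc2ccccc2)COC1=O | intermediate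
19 | (2R,3R)-3-{[tert-butyl(dimethyl)silyl]oxy}-2-methylbutan-1-ol | C[C@@H](O[Si](C)(C)C(C)(C)C)[C@H](C)CO | intermediate
20 | (2S,3R)-3-{[tert-butyl(dimethyl)silyl]oxy}-2-methylbutanal | C[C@@H](O[Si](C)(C)C(C)(C)C)[C@H](C)C=O | intermediate
21 | 3-methylbut-2-en-1-ol | CC(C)=CCO | starting material
22 | tert-butyl 3-methylbut-2-en-1-yl carbonate | CC(C)=CCOC(=O)OC(C)(C)C | intermediate
23 | benzene-1,3,5-triol (phloroglucinol) | Oc1cc(O)cc(O)c1 | starting material
24 | 5-{[tri(propan-2-yl)silyl]oxy}benzene-1,3-diol | CC(C)[Si](Oc1cc(O)cc(O)c1)(C(C)C)C(C)C | intermediate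
25 | [3,5-bis(methoxymethoxy)phenoxy]tri(propan-2-yl)silane | COCOc1cc(OCOC)cc(O[Si](C(C)C)(C(C)C)C(C)C)c1 | intermediate
26 | {2,6-bis(methoxymethoxy)-4-{[tri(propan-2-yl)silyl]oxy}phenyl}lithium | COCOc1cc(O[Si](C(C)C)(C(C)C)C(C)C)cc(OCOC)c1[Li] | intermediate (not isolated)
27 | (2S)-5-methyl-2-(2-methylprop-1-en-1-yl)hex-5-en-1-yl trifluoromethanesulfonate | C=C(C)CC[C@H](COS(=O)(=O)C(F)(F)F)C=C(C)C | intermediate (not isolated)
28 | {3,5-bis(methoxymethoxy)-4-[(2R)-5-methyl-2-(2-methylprop-1-en-1-yl)hex-5-en-1-yl]phenoxy}tri(propan-2-yl)silane | C=C(C)CC[C@H](Cc1c(OCOC)cc(O[Si](C(C)C)(C(C)C)C(C)C)cc1OCOC)C=C(C)C | intermediate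
29 | {2-iodo-3,5-bis(methoxymethoxy)-4-[(2R)-5-methyl-2-(2-methylprop-1-en-1-yl)hex-5-en-1-yl]phenoxy}tri(propan-2-yl)silane | C=C(C)CC[C@H](Cc1c(OCOC)cc(O[Si](C(C)C)(C(C)C)C(C)C)c(I)c1OCOC)C=C(C)C | intermediate
30 | {2,4-bis(methoxymethoxy)-3-[(2R)-5-methyl-2-(2-methylprop-1-en-1-yl)hex-5-en-1-yl]-6-{[tri(propan-2-yl)silyl]oxy}phenyl}lithium | C=C(C)CC[C@H](Cc1c(OCOC)cc(O[Si](C(C)C)(C(C)C)C(C)C)c([Li])c1OCOC)C=C(C)C | intermediate (not isolated)
31 | (1RS,2R,3R)-3-{[tert-butyl(dimethyl)silyl]oxy}-1-{2,4-bis(methoxymethoxy)-3-[(2R)-5-methyl-2-(2-methylprop-1-en-1-yl)hex-5-en-1-yl]-6-{[tri(propan-2-yl)silyl]oxy}phenyl}-2-methylbutan-1-ol (both C-1 epimers) | C=C(C)CC[C@H](Cc1c(OCOC)cc(O[Si](C(C)C)(C(C)C)C(C)C)c(C(O)[C@@H](C)[C@@H](C)O[Si](C)(C)C(C)(C)C)c1OCOC)C=C(C)C | intermediate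
32 | (2S,3R)-3-{[tert-butyl(dimethyl)silyl]oxy}-1-{2,4-bis(methoxymethoxy)-3-[(2R)-5-methyl-2-(2-methylprop-1-en-1-yl)hex-5-en-1-yl]-6-{[tri(propan-2-yl)silyl]oxy}phenyl}-2-methylbutan-1-one | C=C(C)CC[C@H](Cc1c(OCOC)cc(O[Si](C(C)C)(C(C)C)C(C)C)c(C(=O)[C@@H](C)[C@@H](C)O[Si](C)(C)C(C)(C)C)c1OCOC)C=C(C)C | intermediate
33 | (2S,3R)-3-hydroxy-1-{6-hydroxy-2,4-bis(methoxymethoxy)-3-[(2R)-5-methyl-2-(2-methylprop-1-en-1-yl)hex-5-en-1-yl]phenyl}-2-methylbutan-1-one | C=C(C)CC[C@H](Cc1c(OCOC)cc(O)c(C(=O)[C@@H](C)[C@@H](C)O)c1OCOC)C=C(C)C | intermediate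
34 | (2S,3S)-5,7-bis(methoxymethoxy)-2,3-dimethyl-6-[(2R)-5-methyl-2-(2-methylprop-1-en-1-yl)hex-5-en-1-yl]-2,3-dihydro-4H-chromen-4-one | C=C(C)CC[C@H](Cc1c(OCOC)cc2O[C@@H](C)[C@H](C)C(=O)c2c1OCOC)C=C(C)C | intermediate
35 | (2S,3S)-5,7-dihydroxy-2,3-dimethyl-6-[(2R)-5-methyl-2-(2-methylprop-1-en-1-yl)hex-5-en-1-yl]-2,3-dihydro-4H-chromen-4-one | C=C(C)CC[C@H](Cc1c(O)cc2O[C@@H](C)[C@H](C)C(=O)c2c1O)C=C(C)C | intermediate
36 | 3-phenylprop-2-ynal | O=CC#Cc1ccccc1 | starting material
37 | (2S,3S,10R)-5-hydroxy-2,3-dimethyl-6-[(2R)-5-methyl-2-(2-methylprop-1-en-1-yl)hex-5-en-1-yl]-10-phenyl-2,3,9,10-tetrahydro-4H,8H-pyrano[2,3-f]chromene-4,8-dione | C=C(C)CC[C@H](Cc1c(O)c2c(c3c1OC(=O)C[C@@H]3c1ccccc1)O[C@@H](C)[C@H](C)C2=O)C=C(C)C | intermediate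
38 | (2S,3S,6S,10R)-2,3-dimethyl-6-(3-methylbut-2-en-1-yl)-6-[(2R)-5-methyl-2-(2-methylprop-1-en-1-yl)hex-5-en-1-yl]-10-phenyl-2,3,9,10-tetrahydro-4H,8H-pyrano[2,3-f]chromene-4,5,8(6H)-trione | C=C(C)CC[C@@H](C=C(C)C)C[C@@]1(CC=C(C)C)C(=O)C2=C(O[C@@H](C)[C@H](C)C2=O)C2=C1OC(=O)C[C@@H]2c1ccccc1 | intermediate
39 | (3R)-3-{(2S,3S,6S)-4-hydroxy-2,3-dimethyl-6-(3-methylbut-2-en-1-yl)-6-[(2R)-5-methyl-2-(2-methylprop-1-en-1-yl)hex-5-en-1-yl]-5,7-dioxo-3,5,6,7-tetrahydro-2H-chromen-8-yl}-3-phenylpropanoic acid (CNP0155375.2) | C=C(C)CC[C@@H](C=C(C)C)C[C@@]1(CC=C(C)C)C(=O)C2=C(O)[C@@H](C)[C@H](C)OC2=C([C@H](CC(=O)O)c2ccccc2)C1=O | target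

## Step count and risk

Total step count: 23.
Longest linear sequence: 16 steps (steps 1 to 6, then 14 to 23, counted from acid 1).

The three steps most likely to fail:

Step 22 (the proposed new dearomative prenylation). The risks are low facial selectivity on a substrate whose flanks differ only remotely, O-prenylation that does not funnel to carbon, and attack at a ring-fusion carbon. The fallback uses known chemistry, sets out from 37 and comes back at 38. The lithium phenoxide of 37 (LiN(SiMe3)2, toluene, 0 °C) is C-alkylated with 1-bromo-3-methylbut-2-ene, the classical ortho C-alkylation of phenoxides in a non-polar solvent that is used for dearomative prenylation of acylphloroglucinols. This gives 38 together with its C-6 epimer (2S,3S,6R,10R)-2,3-dimethyl-6-(3-methylbut-2-en-1-yl)-6-[(2R)-5-methyl-2-(2-methylprop-1-en-1-yl)hex-5-en-1-yl]-10-phenyl-2,3,9,10-tetrahydro-4H,8H-pyrano[2,3-f]chromene-4,5,8(6H)-trione F5, and the two are separated by preparative HPLC.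

Step 21 (carbene-catalysed annulation on a hindered, polyfunctional phloroglucinol). The risks are low conversion, a poor diastereomer ratio or the wrong sense of induction. The fallback sets out from 35 and comes back at 37. Chromanone 35 is heated with 5-benzylidene-2,2-dimethyl-1,3-dioxane-4,6-dione in pyridine at 90 °C; conjugate addition of C-8, lactonisation onto the 7-OH and loss of acetone and CO2 follow. This gives 37 together with its C-10 epimer (2S,3S,10S)-5-hydroxy-2,3-dimethyl-6-[(2R)-5-methyl-2-(2-methylprop-1-en-1-yl)hex-5-en-1-yl]-10-phenyl-2,3,9,10-tetrahydro-4H,8H-pyrano[2,3-f]chromene-4,8-dione F4, and the two diastereomers are separated by preparative HPLC.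

Step 14 (SN2 of a hindered aryllithium on a β-branched triflate). The risks are elimination of the triflate to the diene and a slow substitution. The fallback is a Negishi cross-coupling that sets out from 25 and 13 and comes back at 28. Aryllithium 26, made from 25 as before, is quenched with I2 to give [4-iodo-3,5-bis(methoxymethoxy)phenoxy]tri(propan-2-yl)silane F1. Alcohol 13 is converted with PPh3, I2 and imidazole into (5S)-5-(iodomethyl)-2,7-dimethylocta-1,6-diene F2, which with zinc dust and LiCl in THF gives [(2S)-5-methyl-2-(2-methylprop-1-en-1-yl)hex-5-en-1-yl]zinc iodide F3. F1 and F3 are then coupled with Pd(OAc)2 and SPhos in THF at 50 °C to give 28.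

## Further compounds

F1 | step 14 | [4-iodo-3,5-bis(methoxymethoxy)phenoxy]tri(propan-2-yl)silane | COCOc1cc(O[Si](C(C)C)(C(C)C)C(C)C)cc(OCOC)c1I
F2 | step 14 | (5S)-5-(iodomethyl)-2,7-dimethylocta-1,6-diene | C=C(C)CC[C@H](CI)C=C(C)C
F3 | step 14 | [(2S)-5-methyl-2-(2-methylprop-1-en-1-yl)hex-5-en-1-yl]zinc iodide | C=C(C)CC[C@H](C[Zn]I)C=C(C)C
F4 | step 21 | (2S,3S,10S)-5-hydroxy-2,3-dimethyl-6-[(2R)-5-methyl-2-(2-methylprop-1-en-1-yl)hex-5-en-1-yl]-10-phenyl-2,3,9,10-tetrahydro-4H,8H-pyrano[2,3-f]chromene-4,8-dione | C=C(C)CC[C@H](Cc1c(O)c2c(c3c1OC(=O)C[C@H]3c1ccccc1)O[C@@H](C)[C@H](C)C2=O)C=C(C)C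
F5 | step 22 | (2S,3S,6R,10R)-2,3-dimethyl-6-(3-methylbut-2-en-1-yl)-6-[(2R)-5-methyl-2-(2-methylprop-1-en-1-yl)hex-5-en-1-yl]-10-phenyl-2,3,9,10-tetrahydro-4H,8H-pyrano[2,3-f]chromene-4,5,8(6H)-trione | C=C(C)CC[C@@H](C=C(C)C)C[C@]1(CC=C(C)C)C(=O)C2=C(O[C@@H](C)[C@H](C)C2=O)C2=C1OC(=O)C[C@@H]2c1ccccc1
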